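**Retrosynthetic overview** (benzofuran numbering: O1, C2 syringyl, C3 CH2OH; ring B = C3a, C4, C5, C6, C7, C7a)
1. The route rests on ring B: a benzene ring with oxygen at C7 and at C5 (1,3 relation), fused to the furan ring through C3a–C7a with O1 on C7a. This is the phenol expected from a dihydrofuranyl vinylketene (C7, C4, C3a, C7a) and a siloxyalkyne (C6, C5).
2. Last disconnection: the C5–vinyl bond of the stilbene, by Heck coupling of C5 triflate 28 with styrene 31; the C5 oxygen left by the benzannulation becomes the triflate.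
3. Key disconnection: ring B (bonds C7–C6, C5–C4, C7–C7a) from diazoketone 17 and (triisopropylsilyloxy)ethyne 20 by Wolff rearrangement and vinylketene–alkyne benzannulation.
4. Furan ring: alkynol 12 is cycloisomerised (O1–C7a bond) and acylated at the future C3a; C2 and C3 come from an Evans syn aldol of butynoyl imide 7 with aldehyde 2.
5. Ring order: syringyl ring (bought), furan ring (step 6), ring B (step 11), resorcinol ring of the stilbene attached (step 17).

Key step: step 11

Remark: read from the SMILES, the target is the (2R,3S) isomer with the syringyl and hydroxymethyl groups trans; Ar = 4-(methoxymethoxy)-3,5-dimethoxyphenyl throughout.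

Step 1
Reactants: 1 syringaldehyde
Product: 2 4-(methoxymethoxy)-3,5-dimethoxybenzaldehyde
Conditions: MOMCl, i-Pr2NEt, CH2Cl2, 0 °C → rt
Reagents that add atoms: chloromethyl methyl ether, COCCl
Why: Williamson-type O-alkylation of the phenoxide masks the only acidic proton as an acetal that is stable to enolates, hydride, base, fluoride and palladium and is removed at the end by mild acid.

Step 2
Reactants: 3 but-3-ynoic acid; 4 (R)-4-benzyl-2-oxazolidinone
Product: 7 (R)-4-benzyl-3-(but-3-ynoyl)oxazolidin-2-one, via but-3-ynoyl chloride 5 (not isolated), via lithium oxazolidinide 6 (not isolated)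
Conditions: 3, (COCl)2, DMF (cat.), CH2Cl2, 0 °C → rt, evaporate; 4, n-BuLi, THF, −78 °C; then 5, −78 °C, cold NH4Cl quench
Reagents that add atoms: none
Why: N-acylation of the lithiated oxazolidinone by the acid chloride at −78 °C needs no amine base and is quenched cold, so the base-induced propargyl to allenyl isomerisation of the but-3-ynoyl group is avoided.

Step 3
Reactants: 7 (R)-4-benzyl-3-(but-3-ynoyl)oxazolidin-2-one; 2 4-(methoxymethoxy)-3,5-dimethoxybenzaldehyde
Product: 10 (R)-4-benzyl-3-[(2R,3R)-2-ethynyl-3-hydroxy-3-Ar-propanoyl]oxazolidin-2-one, via Z dibutylboron enolate 8 (not isolated), via dibutylboron aldolate 9 (not isolated)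
Conditions: Bu2BOTf, i-Pr2NEt, CH2Cl2, −78 °C; then 2, −78 → −20 °C; pH 7 buffer, MeOH, H2O2, 0 °C
Reagents that add atoms: none
Why: Evans syn aldol: soft enolisation gives the Z boron enolate, which reacts through a chair Zimmerman–Traxler transition state on the enolate face away from the benzyl group of the (R)-auxiliary, setting the (2R,3R) syn pair that becomes C3 and C2 of the benzofuran.

Step 4
Reactants: 10 (R)-4-benzyl-3-[(2R,3R)-2-ethynyl-3-hydroxy-3-Ar-propanoyl]oxazolidin-2-one
Product: 11 (1R,2S)-2-ethynyl-1-Ar-propane-1,3-diol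
Conditions: LiBH4, MeOH (1 equiv), THF, 0 °C
Reagents that add atoms: none
Why: Hydride attacks the more electrophilic exocyclic imide carbonyl (reductive removal of the Evans auxiliary, recovered as 4), and the cold, weakly basic medium should not trigger retro-aldol or epimerisation at the propargylic centre.

Step 5
Reactants: 11 (1R,2S)-2-ethynyl-1-Ar-propane-1,3-diol
Product: 12 (1R,2S)-2-[(tert-butyldimethylsilyloxy)methyl]-1-Ar-but-3-yn-1-ol
Conditions: TBSCl, imidazole, CH2Cl2, 0 °C
Reagents that add atoms: tert-butyldimethylsilyl chloride, CC(C)(C)[Si](C)(C)Cl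
Why: Silylation is faster at the unhindered primary hydroxyl than at the secondary benzylic one, and it blocks the hydroxyl that would otherwise also cyclise onto the alkyne in step 6.

Step 6
Reactants: 12 (1R,2S)-2-[(tert-butyldimethylsilyloxy)methyl]-1-Ar-but-3-yn-1-ol
Product: 13 (2R,3S)-3-[(tert-butyldimethylsilyloxy)methyl]-2-Ar-2,3-dihydrofuran
Conditions: W(CO)6 (25 mol %), Et3N, THF, hν (350 nm), 55 °C
Reagents that add atoms: none
Why: Alkynol cycloisomerisation: photogenerated W(CO)5(NEt3) converts the terminal alkyne into a tungsten vinylidene, the benzylic hydroxyl adds to its carbene carbon and amine-mediated proton transfer releases the enol ether, so O1–C7a forms without touching C2 or C3 and the syn aldol relationship appears as the trans ring substitution.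

Step 7
Reactants: 13 (2R,3S)-3-[(tert-butyldimethylsilyloxy)methyl]-2-Ar-2,3-dihydrofuran
Product: 14 2,2,2-trichloro-1-[(4S,5R)-4-[(tert-butyldimethylsilyloxy)methyl]-5-Ar-4,5-dihydrofuran-3-yl]ethan-1-one
Conditions: Cl3CCOCl, pyridine, CH2Cl2, 0 °C → rt
Reagents that add atoms: trichloroacetyl chloride, O=C(Cl)C(Cl)(Cl)Cl
Why: Electrophilic acylation of an enol ether at its β-carbon (the future C3a) by the highly electrophilic acid chloride, with pyridine taking up HCl, is the standard entry to 3-acyl-4,5-dihydrofurans and leaves a stable push–pull enone.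

Step 8
Reactants: 14 2,2,2-trichloro-1-[(4S,5R)-4-[(tert-butyldimethylsilyloxy)methyl]-5-Ar-4,5-dihydrofuran-3-yl]ethan-1-one
Product: 15 (4S,5R)-4-[(tert-butyldimethylsilyloxy)methyl]-5-Ar-4,5-dihydrofuran-3-carboxylic acid
Conditions: LiOH, THF/H2O, 0 °C → rt; then 0.5 M HCl to pH 4, 0 °C
Reagents that add atoms: lithium hydroxide, [Li+].[OH-]
Why: Haloform-type cleavage: hydroxide adds to the trichloromethyl ketone and expels trichloromethanide (collected as chloroform), giving the vinylogous carbonic acid, and the brief mildly acidic work-up is tolerated by the MOM, silyl and enol ether groups.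

Step 9
Reactants: 15 (4S,5R)-4-[(tert-butyldimethylsilyloxy)methyl]-5-Ar-4,5-dihydrofuran-3-carboxylic acid
Product: 17 2-diazo-1-[(4S,5R)-4-[(tert-butyldimethylsilyloxy)methyl]-5-Ar-4,5-dihydrofuran-3-yl]ethan-1-one, via acid chloride 16 (not isolated)
Conditions: Me2C=C(Cl)NMe2, CH2Cl2, 0 °C → rt; then CH2N2, Et3N, Et2O, 0 °C
Reagents that add atoms: diazomethane, C=[N+]=[N-]
Why: First stage of the Arndt–Eistert sequence in its Newman–Beal form: the chloroenamine (Ghosez reagent) makes the acid chloride without free HCl, diazomethane is C-acylated and Et3N takes the proton (no α-hydrogen, hence no ketene), while the donor-substituted trisubstituted C=C is a poor dipolarophile.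

Step 10
Reactants: 18 3-phenylisoxazole
Product: 20 (triisopropylsilyloxy)ethyne, via lithium ethynolate 19 (not isolated)
Conditions: LiN(i-Pr)2, THF, −78 → 0 °C; then TIPSCl, −78 °C → rt
Reagents that add atoms: triisopropylsilyl chloride, CC(C)[Si](Cl)(C(C)C)C(C)C
Why: Deprotonation at C5 of the isoxazole triggers cycloreversion to benzonitrile and lithium ethynolate, and the bulky silyl chloride silylates the ynolate on oxygen (ynolate O-silylation), giving the siloxyalkyne, which is distilled and used at once.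

Step 11
Reactants: 17 2-diazo-1-[(4S,5R)-4-[(tert-butyldimethylsilyloxy)methyl]-5-Ar-4,5-dihydrofuran-3-yl]ethan-1-one; 20 (triisopropylsilyloxy)ethyne
Product: 25 (2R,3S)-3-[(tert-butyldimethylsilyloxy)methyl]-2-Ar-5-(triisopropylsilyloxy)-2,3-dihydro-1-benzofuran-7-ol, via vinylketene 21 (not isolated), via cyclobutenone 22 (not isolated), via dienylketene 23 (not isolated), via cyclohexadienone 24 (not isolated)
Conditions: 20 (1.5 equiv), ClCH2CH2Cl, hν (Hg lamp, Pyrex filter, >300 nm), rt; then 80 °C in the dark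
Reagents that add atoms: none
Why: Light expels N2 from 17 and the dihydrofuranyl group migrates to the former diazo carbon (Wolff rearrangement), giving vinylketene 21 (O=C7=C4H–C3a=C7aH), whose ketene C=C bond takes up alkyne 20 in a (2+2) cycloaddition to cyclobutenone 22; on warming 22 opens by four-electron electrocyclic cleavage of the C7–C4 bond to dienylketene 23, which closes between C7 and C7a and tautomerises from dienone 24 to phenol 25. The closest known reaction type is the Danheiser benzannulation in its photochemical Wolff form, in which α,β-unsaturated and heteroaryl α-diazo ketones combine with siloxyalkynes to give resorcinol monosilyl ethers. Ring B is closed by a thermal six-electron (disrotatory) electrocyclisation of the E dienylketene onto the enol ether carbon C7a, the four-membered ring of 22 being only a transient product of the (2+2) step. No stereocentre is created in 25 (C4 of 22 and C7a of 24 are lost on opening and aromatisation), and C2 and C3 lie outside the reacting π system, so the trans (2R,3S) pair from the aldol step is carried through unchanged. The step needs regioselective alkyne uptake, which the polarity of 20 secures, since its nucleophilic CH carbon bonds to the electrophilic ketene carbon C7 and thus places hydrogen at C6 and the silyloxy group at C5. It also needs selective excitation, secured by the long-wavelength absorption of the push–pull diazo enone (Pyrex-filtered light is not absorbed by the arene or by 20), with 20 in excess to outrun ketene dimerisation and acylation of the product phenol.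

Step 12
Reactants: 25 (2R,3S)-3-[(tert-butyldimethylsilyloxy)methyl]-2-Ar-5-(triisopropylsilyloxy)-2,3-dihydro-1-benzofuran-7-ol
Product: 26 (2R,3S)-3-[(tert-butyldimethylsilyloxy)methyl]-7-methoxy-2-Ar-5-(triisopropylsilyloxy)-2,3-dihydro-1-benzofuran
Conditions: MeI, K2CO3, acetone, 40 °C
Reagents that add atoms: iodomethane, CI
Why: Williamson methylation of the single free phenol (C7–OH) under conditions in which the aryl triisopropylsilyl ether and the alkyl silyl ether persist.

Step 13
Reactants: 26 (2R,3S)-3-[(tert-butyldimethylsilyloxy)methyl]-7-methoxy-2-Ar-5-(triisopropylsilyloxy)-2,3-dihydro-1-benzofuran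
Product: 27 (2R,3S)-3-(hydroxymethyl)-7-methoxy-2-Ar-2,3-dihydro-1-benzofuran-5-ol
Conditions: Bu4NF, THF, 0 °C → rt, argon
Reagents that add atoms: none
Why: Fluoride-induced desilylation through pentacoordinate silicon removes both silyl ethers, freeing the C5 phenol and the primary alcohol while the MOM acetal is inert.

Step 14
Reactants: 27 (2R,3S)-3-(hydroxymethyl)-7-methoxy-2-Ar-2,3-dihydro-1-benzofuran-5-ol
Product: 28 (2R,3S)-3-(hydroxymethyl)-7-methoxy-2-Ar-2,3-dihydro-1-benzofuran-5-yl trifluoromethanesulfonate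
Conditions: PhNTf2, Et3N, CH2Cl2, 0 °C → rt
Reagents that add atoms: N-phenylbis(trifluoromethanesulfonimide), O=S(=O)(N(c1ccccc1)S(=O)(=O)C(F)(F)F)C(F)(F)F
Why: Chemoselective O-triflation: the mild triflyl donor reacts with the phenoxide formed by Et3N and not with the neutral primary alcohol, so the C3 hydroxymethyl group needs no protection.

Step 15
Reactants: 29 3,5-dihydroxybenzaldehyde
Product: 30 3,5-bis(methoxymethoxy)benzaldehyde
Conditions: MOMCl, i-Pr2NEt, CH2Cl2, 0 °C → rt
Reagents that add atoms: chloromethyl methyl ether, COCCl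
Why: Twofold Williamson-type O-alkylation of the phenols gives the acetal-protected aldehyde with the same protecting group as on the syringyl ring.

Step 16
Reactants: 30 3,5-bis(methoxymethoxy)benzaldehyde
Product: 31 1-ethenyl-3,5-bis(methoxymethoxy)benzene
Conditions: Ph3PCH3Br, KOt-Bu, THF, 0 °C → rt
Reagents that add atoms: methyltriphenylphosphonium bromide, C[P+](c1ccccc1)(c1ccccc1)c1ccccc1.[Br-]
Why: Wittig methylenation of the aromatic aldehyde with the non-stabilised ylide gives the styrene.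

Step 17
Reactants: 28 (2R,3S)-3-(hydroxymethyl)-7-methoxy-2-Ar-2,3-dihydro-1-benzofuran-5-yl trifluoromethanesulfonate; 31 1-ethenyl-3,5-bis(methoxymethoxy)benzene
Product: 32 [(2R,3S)-5-[(E)-2-[3,5-bis(methoxymethoxy)phenyl]ethenyl]-7-methoxy-2-Ar-2,3-dihydro-1-benzofuran-3-yl]methanol
Conditions: 31 (1.5 equiv), PdCl2(PPh3)2 (5 mol %), LiCl, Et3N, DMF, 100 °C
Reagents that add atoms: none
Why: Mizoroki–Heck reaction: the aryl triflate adds oxidatively to zerovalent palladium formed in situ, chloride from LiCl keeps the arylpalladium species neutral so that the aryl group is delivered to the terminal styrene carbon, and syn β-hydride elimination gives the E stilbene.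

Step 18
Reactants: 32 [(2R,3S)-5-[(E)-2-[3,5-bis(methoxymethoxy)phenyl]ethenyl]-7-methoxy-2-Ar-2,3-dihydro-1-benzofuran-3-yl]methanol
Product: 33 Gnetucleistol F
Conditions: HCl (3 M aq.), MeOH/THF, rt → 40 °C, dark, argon
Reagents that add atoms: none
Why: Acid-catalysed acetal exchange with methanol cleaves the three aryl MOM ethers under conditions mild enough for the stilbene and the benzylic C2–O1 bond, whose trans arrangement is in any case the thermodynamically preferred one.

**Compound list**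
1 | syringaldehyde | COc1cc(C=O)cc(OC)c1O | starting material
2 | 4-(methoxymethoxy)-3,5-dimethoxybenzaldehyde | COCOc1c(OC)cc(C=O)cc1OC | intermediate
3 | but-3-ynoic acid | C#CCC(=O)O | starting material
4 | (R)-4-benzyl-2-oxazolidinone | O=C1OC[C@@H](Cc2ccccc2)N1 | starting material
5 | but-3-ynoyl chloride | C#CCC(=O)Cl | intermediate
6 | lithium (R)-4-benzyl-2-oxooxazolidin-3-ide | [Li+].O=C1OC[C@@H](Cc2ccccc2)[N-]1 | intermediate
7 | (R)-4-benzyl-3-(but-3-ynoyl)oxazolidin-2-one | C#CCC(=O)N1[C@H](Cc2ccccc2)COC1=O | intermediate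
8 | (R)-4-benzyl-3-[(1Z)-1-(dibutylboryloxy)but-1-en-3-yn-1-yl]oxazolidin-2-one | C#C/C=C(\OB(CCCC)CCCC)N1[C@H](Cc2ccccc2)COC1=O | intermediate
9 | O-dibutylboryl derivative of aldol 10 | C#C[C@H]([C@@H](OB(CCCC)CCCC)c1cc(OC)c(OCOC)c(OC)c1)C(=O)N1[C@H](Cc2ccccc2)COC1=O | intermediate
10 | (R)-4-benzyl-3-[(2R,3R)-2-ethynyl-3-hydroxy-3-[4-(methoxymethoxy)-3,5-dimethoxyphenyl]propanoyl]oxazolidin-2-one | C#C[C@H]([C@@H](O)c1cc(OC)c(OCOC)c(OC)c1)C(=O)N1[C@H](Cc2ccccc2)COC1=O | intermediate
11 | (1R,2S)-2-ethynyl-1-[4-(methoxymethoxy)-3,5-dimethoxyphenyl]propane-1,3-diol | C#C[C@H]([C@@H](O)c1cc(OC)c(OCOC)c(OC)c1)CO | intermediate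
12 | (1R,2S)-2-[(tert-butyldimethylsilyloxy)methyl]-1-[4-(methoxymethoxy)-3,5-dimethoxyphenyl]but-3-yn-1-ol | C#C[C@H]([C@@H](O)c1cc(OC)c(OCOC)c(OC)c1)CO[Si](C)(C)C(C)(C)C | intermediate
13 | (2R,3S)-3-[(tert-butyldimethylsilyloxy)methyl]-2-[4-(methoxymethoxy)-3,5-dimethoxyphenyl]-2,3-dihydrofuran | COCOc1c(OC)cc([C@@H]2OC=C[C@H]2CO[Si](C)(C)C(C)(C)C)cc1OC | intermediate
14 | 2,2,2-trichloro-1-[(4S,5R)-4-[(tert-butyldimethylsilyloxy)methyl]-5-[4-(methoxymethoxy)-3,5-dimethoxyphenyl]-4,5-dihydrofuran-3-yl]ethan-1-one | COCOc1c(OC)cc([C@@H]2OC=C(C(=O)C(Cl)(Cl)Cl)[C@H]2CO[Si](C)(C)C(C)(C)C)cc1OC | intermediate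
15 | (4S,5R)-4-[(tert-butyldimethylsilyloxy)methyl]-5-[4-(methoxymethoxy)-3,5-dimethoxyphenyl]-4,5-dihydrofuran-3-carboxylic acid | COCOc1c(OC)cc([C@@H]2OC=C(C(=O)O)[C@H]2CO[Si](C)(C)C(C)(C)C)cc1OC | intermediate
16 | (4S,5R)-4-[(tert-butyldimethylsilyloxy)methyl]-5-[4-(methoxymethoxy)-3,5-dimethoxyphenyl]-4,5-dihydrofuran-3-carbonyl chloride | COCOc1c(OC)cc([C@@H]2OC=C(C(=O)Cl)[C@H]2CO[Si](C)(C)C(C)(C)C)cc1OC | intermediate
17 | 2-diazo-1-[(4S,5R)-4-[(tert-butyldimethylsilyloxy)methyl]-5-[4-(methoxymethoxy)-3,5-dimethoxyphenyl]-4,5-dihydrofuran-3-yl]ethan-1-one | COCOc1c(OC)cc([C@@H]2OC=C(C(=O)C=[N+]=[N-])[C@H]2CO[Si](C)(C)C(C)(C)C)cc1OC | intermediate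
18 | 3-phenylisoxazole | c1ccc(cc1)-c1ccon1 | starting material
19 | lithium ethynolate | [Li+].[O-]C#C | intermediate
20 | (triisopropylsilyloxy)ethyne | C#CO[Si](C(C)C)(C(C)C)C(C)C | intermediate
21 | 2-[(4S,5R)-4-[(tert-butyldimethylsilyloxy)methyl]-5-Ar-4,5-dihydrofuran-3-yl]ethen-1-one (vinylketene) | COCOc1c(OC)cc([C@@H]2OC=C(C=C=O)[C@H]2CO[Si](C)(C)C(C)(C)C)cc1OC | intermediate
22 | 4-[(4S,5R)-4-[(tert-butyldimethylsilyloxy)methyl]-5-Ar-4,5-dihydrofuran-3-yl]-3-(triisopropylsilyloxy)cyclobut-2-en-1-one (both epimers at the ring CH) | COCOc1c(OC)cc([C@@H]2OC=C(C3C(=O)C=C3O[Si](C(C)C)(C(C)C)C(C)C)[C@H]2CO[Si](C)(C)C(C)(C)C)cc1OC | intermediate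
23 | (3E)-4-[(4S,5R)-4-[(tert-butyldimethylsilyloxy)methyl]-5-Ar-4,5-dihydrofuran-3-yl]-3-(triisopropylsilyloxy)buta-1,3-dien-1-one (dienylketene) | COCOc1c(OC)cc([C@@H]2OC=C(/C=C(/O[Si](C(C)C)(C(C)C)C(C)C)C=C=O)[C@H]2CO[Si](C)(C)C(C)(C)C)cc1OC | intermediate
24 | (2R,3S)-3-[(tert-butyldimethylsilyloxy)methyl]-2-Ar-5-(triisopropylsilyloxy)-3,7a-dihydro-1-benzofuran-7(2H)-one (both epimers at C7a) | COCOc1c(OC)cc([C@@H]2OC3C(=O)C=C(O[Si](C(C)C)(C(C)C)C(C)C)C=C3[C@H]2CO[Si](C)(C)C(C)(C)C)cc1OC | intermediate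
25 | (2R,3S)-3-[(tert-butyldimethylsilyloxy)methyl]-2-[4-(methoxymethoxy)-3,5-dimethoxyphenyl]-5-(triisopropylsilyloxy)-2,3-dihydro-1-benzofuran-7-ol | COCOc1c(OC)cc([C@@H]2Oc3c(O)cc(O[Si](C(C)C)(C(C)C)C(C)C)cc3[C@H]2CO[Si](C)(C)C(C)(C)C)cc1OC | intermediate
26 | (2R,3S)-3-[(tert-butyldimethylsilyloxy)methyl]-7-methoxy-2-[4-(methoxymethoxy)-3,5-dimethoxyphenyl]-5-(triisopropylsilyloxy)-2,3-dihydro-1-benzofuran | COCOc1c(OC)cc([C@@H]2Oc3c(OC)cc(O[Si](C(C)C)(C(C)C)C(C)C)cc3[C@H]2CO[Si](C)(C)C(C)(C)C)cc1OC | intermediate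
27 | (2R,3S)-3-(hydroxymethyl)-7-methoxy-2-[4-(methoxymethoxy)-3,5-dimethoxyphenyl]-2,3-dihydro-1-benzofuran-5-ol | COCOc1c(OC)cc([C@@H]2Oc3c(OC)cc(O)cc3[C@H]2CO)cc1OC | intermediate
28 | (2R,3S)-3-(hydroxymethyl)-7-methoxy-2-[4-(methoxymethoxy)-3,5-dimethoxyphenyl]-2,3-dihydro-1-benzofuran-5-yl trifluoromethanesulfonate | COCOc1c(OC)cc([C@@H]2Oc3c(OC)cc(OS(=O)(=O)C(F)(F)F)cc3[C@H]2CO)cc1OC | intermediate
29 | 3,5-dihydroxybenzaldehyde | O=Cc1cc(O)cc(O)c1 | starting material
30 | 3,5-bis(methoxymethoxy)benzaldehyde | COCOc1cc(C=O)cc(OCOC)c1 | intermediate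
31 | 1-ethenyl-3,5-bis(methoxymethoxy)benzene | C=Cc1cc(OCOC)cc(OCOC)c1 | intermediate
32 | [(2R,3S)-5-[(E)-2-[3,5-bis(methoxymethoxy)phenyl]ethenyl]-7-methoxy-2-[4-(methoxymethoxy)-3,5-dimethoxyphenyl]-2,3-dihydro-1-benzofuran-3-yl]methanol | COCOc1c(OC)cc([C@@H]2Oc3c(OC)cc(/C=C/c4cc(OCOC)cc(OCOC)c4)cc3[C@H]2CO)cc1OC | intermediate
33 | Gnetucleistol F, 5-[(E)-2-[(2R,3S)-2-(4-hydroxy-3,5-dimethoxyphenyl)-3-(hydroxymethyl)-7-methoxy-2,3-dihydro-1-benzofuran-5-yl]ethenyl]benzene-1,3-diol | COc1cc([C@@H]2Oc3c(OC)cc(/C=C/c4cc(O)cc(O)c4)cc3[C@H]2CO)cc(OC)c1O | target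

**Step count**
Total: 18 steps. Longest linear sequence: 14 steps (steps 1, 3–9, 11–14, 17, 18).

**Steps most likely to fail**

Step 11. The photolysis may be diverted before the 1,2-shift (carbene insertion or secondary photolysis of the electron-rich product), the product phenol may be acylated by ketene intermediates, or the cyclobutenone may fail to open cleanly under the one-pot conditions. The fallback generates the same vinylketene thermally and in the dark; it sets out from diazoketone 17 and comes back at phenol 25. Wolff rearrangement of 17 with PhCO2Ag (cat.) and Et3N in THF/H2O should give the homologous 2-[(4S,5R)-4-[(tert-butyldimethylsilyloxy)methyl]-5-Ar-4,5-dihydrofuran-3-yl]acetic acid F1 (Arndt–Eistert homologation). The chloroenamine Me2C=C(Cl)NMe2 should convert it into 2-[(4S,5R)-4-[(tert-butyldimethylsilyloxy)methyl]-5-Ar-4,5-dihydrofuran-3-yl]acetyl chloride F2. Slow addition of Et3N to F2 and alkyne 20 in toluene at rt should form vinylketene 21 by dehydrochlorination and trap it as cyclobutenone 22, which is isolated here. Heating 22 in toluene at 110 °C (thermal cyclobutenone benzannulation) should then give 25.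

Step 3. The 3-butynoyl imide or its enolate may isomerise to the allenoyl system before C–C bond formation, and the electron-rich benzylic aldolate may undergo retro-aldol during work-up, eroding both conversion and syn selectivity. The fallback replaces the alkyne by an allyl group and closes the furan ring by lactol dehydration; it sets out from auxiliary 4 and aldehyde 2 and comes back at dihydrofuran 13. Acylation of 4 (n-BuLi, pent-4-enoyl chloride, THF, −78 °C) should give (R)-4-benzyl-3-(pent-4-enoyl)oxazolidin-2-one F3. Its Evans syn aldol with 2 (Bu2BOTf, i-Pr2NEt) should give (R)-4-benzyl-3-[(2R)-2-[(R)-hydroxy(Ar)methyl]pent-4-enoyl]oxazolidin-2-one F4. LiBH4 should reduce this to (1R,2S)-1-Ar-2-(prop-2-en-1-yl)propane-1,3-diol F5, and TBSCl/imidazole should give (1R,2S)-2-[(tert-butyldimethylsilyloxy)methyl]-1-Ar-pent-4-en-1-ol F6. Lemieux–Johnson cleavage (OsO4 cat., NaIO4, 2,6-lutidine, dioxane/H2O) should give the lactol (4S,5R)-4-[(tert-butyldimethylsilyloxy)methyl]-5-Ar-oxolan-2-ol F7. Dehydration through the anomeric mesylate (MsCl, Et3N, CH2Cl2, −20 °C → reflux) should give 13.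

Step 9. Diazomethane may add as a 1,3-dipole across the conjugated C=C bond instead of being acylated, or the diazoketone may be captured by HCl as the chloromethyl ketone. The fallback installs the diazo group by diazo transfer onto a methyl ketone; it sets out from acid 15 and comes back at diazoketone 17. Amide coupling of 15 (MeNHOMe·HCl, EDC·HCl, i-Pr2NEt, CH2Cl2) should give the Weinreb amide (4S,5R)-N-methoxy-N-methyl-4-[(tert-butyldimethylsilyloxy)methyl]-5-Ar-4,5-dihydrofuran-3-carboxamide F8. MeMgBr (THF, 0 °C) should give the methyl ketone 1-[(4S,5R)-4-[(tert-butyldimethylsilyloxy)methyl]-5-Ar-4,5-dihydrofuran-3-yl]ethan-1-one F9. Kinetic enolisation with LiN(SiMe3)2 (THF, −78 °C) and trifluoroacetylation with CF3CO2CH2CF3 should give 4,4,4-trifluoro-1-[(4S,5R)-4-[(tert-butyldimethylsilyloxy)methyl]-5-Ar-4,5-dihydrofuran-3-yl]butane-1,3-dione F10, which is not isolated. Treatment with MsN3, Et3N and H2O in MeCN (detrifluoroacetylative diazo transfer) should give 17.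

**Further compounds**
F1 | step 11 | 2-[(4S,5R)-4-[(tert-butyldimethylsilyloxy)methyl]-5-[4-(methoxymethoxy)-3,5-dimethoxyphenyl]-4,5-dihydrofuran-3-yl]acetic acid | COCOc1c(OC)cc([C@@H]2OC=C(CC(=O)O)[C@H]2CO[Si](C)(C)C(C)(C)C)cc1OC
F2 | step 11 | 2-[(4S,5R)-4-[(tert-butyldimethylsilyloxy)methyl]-5-[4-(methoxymethoxy)-3,5-dimethoxyphenyl]-4,5-dihydrofuran-3-yl]acetyl chloride | COCOc1c(OC)cc([C@@H]2OC=C(CC(=O)Cl)[C@H]2CO[Si](C)(C)C(C)(C)C)cc1OC
F3 | step 3 | (R)-4-benzyl-3-(pent-4-enoyl)oxazolidin-2-one | C=CCCC(=O)N1[C@H](Cc2ccccc2)COC1=O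
F4 | step 3 | (R)-4-benzyl-3-[(2R)-2-[(R)-hydroxy[4-(methoxymethoxy)-3,5-dimethoxyphenyl]methyl]pent-4-enoyl]oxazolidin-2-one | C=CC[C@H]([C@@H](O)c1cc(OC)c(OCOC)c(OC)c1)C(=O)N1[C@H](Cc2ccccc2)COC1=O
F5 | step 3 | (1R,2S)-1-[4-(methoxymethoxy)-3,5-dimethoxyphenyl]-2-(prop-2-en-1-yl)propane-1,3-diol | C=CC[C@H]([C@@H](O)c1cc(OC)c(OCOC)c(OC)c1)CO
F6 | step 3 | (1R,2S)-2-[(tert-butyldimethylsilyloxy)methyl]-1-[4-(methoxymethoxy)-3,5-dimethoxyphenyl]pent-4-en-1-ol | C=CC[C@H]([C@@H](O)c1cc(OC)c(OCOC)c(OC)c1)CO[Si](C)(C)C(C)(C)C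
F7 | step 3 | (4S,5R)-4-[(tert-butyldimethylsilyloxy)methyl]-5-[4-(methoxymethoxy)-3,5-dimethoxyphenyl]oxolan-2-ol (both anomers) | COCOc1c(OC)cc([C@@H]2OC(O)C[C@H]2CO[Si](C)(C)C(C)(C)C)cc1OC
F8 | step 9 | (4S,5R)-N-methoxy-N-methyl-4-[(tert-butyldimethylsilyloxy)methyl]-5-[4-(methoxymethoxy)-3,5-dimethoxyphenyl]-4,5-dihydrofuran-3-carboxamide | COCOc1c(OC)cc([C@@H]2OC=C(C(=O)N(C)OC)[C@H]2CO[Si](C)(C)C(C)(C)C)cc1OC
F9 | step 9 | 1-[(4S,5R)-4-[(tert-butyldimethylsilyloxy)methyl]-5-[4-(methoxymethoxy)-3,5-dimethoxyphenyl]-4,5-dihydrofuran-3-yl]ethan-1-one | COCOc1c(OC)cc([C@@H]2OC=C(C(C)=O)[C@H]2CO[Si](C)(C)C(C)(C)C)cc1OC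
F10 | step 9 | 4,4,4-trifluoro-1-[(4S,5R)-4-[(tert-butyldimethylsilyloxy)methyl]-5-[4-(methoxymethoxy)-3,5-dimethoxyphenyl]-4,5-dihydrofuran-3-yl]butane-1,3-dione | COCOc1c(OC)cc([C@@H]2OC=C(C(=O)CC(=O)C(F)(F)F)[C@H]2CO[Si](C)(C)C(C)(C)C)cc1OC
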